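## Analysis of the target

The target is a dearomatised acylphloroglucinol: ring A (C4a, C5, C6, C7, C8, C8a in chroman numbering) is a cyclohexene-5,7-dione whose C8=C8a bond carries the ring oxygen O1, and ring B (O1, C2, C3, C4, C4a, C8a) is a 2,3-dimethyldihydropyranone whose C4 carbonyl is enolised towards C4a and hydrogen-bonded to the C5 carbonyl. It has five stereocentres: C2 (R) and C3 (R), trans on ring B; the quaternary C6 (S) between the C5 and C7 carbonyls, which carries a prenyl group and an eleven-carbon chain; C2′ (R) of that chain, which bears an isobutenyl and a 3-methylbut-3-enyl group; and the benzylic carbon (R) of the 3-phenylpropanoic acid on C8. Only C2 and C3 are adjacent; C2′ is insulated from C6 by the C1′ methylene and the benzylic carbon by C7 and C8, and no ring joins these centres, so none of them can pass its configuration on to another. The sensitive groups are three isolated alkenes (two trisubstituted, one 1,1-disubstituted) that close onto enol oxygens or the carboxyl group in strong acid, an acidic β-triketone, an epimerisable C3 next to the C4 carbonyl, and a ring B that can open by retro-oxa-Michael reaction in strong base. The hardest point is C6: both of its carbon substituents are CH2R groups and it is stereogenic only because C4a and C8 carry different substituents, so its configuration is decided when these two positions are first told apart. A second point is that ring B has to close on the oxygen of C8a and not on that of C5. The plan is built on the observation that C6 is the central carbon of a malonyl unit and that the triad C6–C1′–C2′ maps onto a cyclopropane spiro-fused to a cyclic malonate, in which the isobutenyl group on C2′ is the donor and the bond from C2′ to the next chain carbon C3′ is the one made on ring opening.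

## Retrosynthetic reasoning

30 to 29. The last operation only unmasks the carboxylic acid. The allyl ester 29 is chosen because it is removed under neutral conditions that leave the acid-sensitive alkenes, C3 and ring B untouched.

29 to 27 (through 28). The O1–C8a bond is cut, which opens ring B to the hydroxy triketone 28 and its silyl ether 27. In the forward direction the C2 hydroxyl adds to the C8a carbonyl and water is lost. The C2–O bond is never broken, so C2 is carried over with retention and both ring B stereocentres can be brought in with the anti acid 25. Cutting C2–O1 instead, as a conjugate closure onto an unsaturated ketone, would create C2 without any control element.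

27 to 20 and 25. The C4–C4a bond is cut. C4a is the only ring carbon of 20 that still carries hydrogen between two carbonyls, so C-acylation has a single productive site. Acid 25 comes from the hydroxy ester 21 by diastereoselective methylation of dianion 22 to 23, silylation to 24 and saponification.

20 to 16 and 17 (through 18 and 19). The bond from C8 to the benzylic carbon is cut. The forward reaction is an amine-catalysed conjugate addition of trione 16 to enal 17, in which the catalyst sets the benzylic centre. It is also the first event that distinguishes C4a from C8, so C6 becomes stereogenic here. This order is preferred because acylating 16 with 25 first would differentiate the two ring CH2 positions with no chiral influence other than the remote C2′. Lactol 18 is oxidised to lactone 19, and 19 is opened to ester 20.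

16 to 12 and 13 (through 14 and 15). The C5–C4a and C7–C8 bonds are cut. Keto diester 13 supplies C4a, C8a and C8; its ester groups activate both methylene groups for C-acylation by dichloride 12 and are removed afterwards through 14 and 15. Trione 16 is constitutionally symmetric about C6, so no stereochemical question arises.

12 to 10 (through 11). This is functional-group interchange only: acylal 10 is hydrolysed to diacid 11, which is activated as 12.

10 to 4, 6 and 7 (through 8 and 9). This is the key disconnection. The C2′–C3′ bond and the bond from C6 to the prenyl CH2 are cut. In the forward step cuprate 8, made from Grignard reagent 6, opens cyclopropane 4 at C2′ with inversion, and enolate 9 is trapped by bromide 7. Both carbon substituents of C6 and the C2′ stereocentre are thus installed in one flask while C6 is still a symmetric malonyl carbon.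

4 to 2 and 3; 2 to 1; 6 to 5. The cyclopropane is cut into ylide 2, a carbene equivalent of 1, and the terminal alkene of diene 3. Asymmetric carbene transfer sets the single stereocentre that the key step then relays to C2′. Grignard reagent 6 is made from bromide 5.

## Alternatives that were turned down

Alternative 1: The isobutenyl group on C2′ is traded for a hydroxymethyl group, and the disconnection is a temporary bond from that oxygen to the C5 carbon of a trione that is symmetric about C6. In the forward sense a sulfonic acid in moist solvent would let the primary alcohol form a six-membered cyclic enol ether reversibly with either flanking carbonyl, and the mixture should drain into the bicyclic vinylogous ester A1, in which the chain branch and the angular prenyl group are trans.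
- For: C6 would be fixed under thermodynamic control inside a ring, with the nearest stereocentre as the control element. This is precisely where the chosen route is weakest. The tether also makes C4a and C8 constitutionally different.
- Against: the equilibrium only decides which of two similar groups on C6 is axial on the new ring, so the bias is real but small. The acid equilibration places a prenyl group beside enol oxygens under conditions in which such groups close to chromans. Afterwards the tether has to be hydrolysed and the CH2OH group rebuilt into the isobutenyl group through an α-branched aldehyde, which endangers C2′ and adds steps.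
- Comparison: it is stronger on C6 and weaker on step economy and on the safety of C2′. The chosen route offers instead the complete carbon environment of C6 from one flask, with C2′ transferred stereospecifically from a cyclopropane.

Alternative 2: The C1′–C2′ bond is cut on an aromatic precursor that already carries ring B and the C8 side chain. Base would release an ortho-quinone methide at C6, a catalyst-bound enamine of a seven-carbon aldehyde would add to its exocyclic carbon, and the aldehyde would then close on O5 to give lactol A2.
- For: on an aromatic core the regiochemistry of ring B is unambiguous, whereas the chosen route has to argue for it. Aminocatalytic addition sets C2′ dependably, and the lactol carbon is a direct precursor of the isobutenyl group.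
- Against: the precursor is a hexasubstituted benzene with three phenolic oxygens that must be told apart. C6 becomes quaternary last, by alkylative dearomatisation, where carbon versus oxygen prenylation and the facial choice relative to a flexible lactol are both open. The catalyst must also override three stereocentres already present.
- Comparison: it is stronger on ring B and on the order in which stereocentres are set. The chosen route makes the quaternary carbon early, by C-alkylation of a malonyl enolate, where neither the carbon/oxygen nor the facial question exists, and it is shorter up to that point.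

Alternative 3: The C4a–C5 bond is cut. A preformed chiral dihydropyranone that carries the C8 side chain and a C7 ketone is linked through C6 to a methyl ester; an alkoxide base would generate the cross-conjugated dienolate, whose C4a terminus attacks the ester and closes ring A to give A3.
- For: ring B, its two stereocentres and the O1–C8a connection exist before ring A, so the regiochemical risk of the chosen endgame does not arise. The route is convergent and ends one deprotection away from the target.
- Against: C6 must already be an acyclic quaternary stereocentre with two different acyl arms, which means desymmetrising a malonate that bears two CH2R groups, the same problem in a less tractable place. The ring closure is the attack of a hindered dienolate terminus on a neopentyl ester. Removing the tert-butyl ester then needs acid, which threatens the prenyl groups.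
- Comparison: it is better on ring B regiochemistry. The chosen route keeps C6 symmetric through all robust C–C bond formations and reaches the substrate of its key step in two steps.

Key step: step 4

Remarks on the chemistry
- The ring A tricarbonyl compounds are tautomeric mixtures. Each is drawn as one enol form (14 and 15 as the form in which the two arms on C6 are equal), and stereodescriptors refer to the form drawn.
- The enantiomer of Rh2(PTTL)4 that delivers the (1S)-cyclopropane 4 is used in step 2; the configuration is checked on 4 before the key step.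

## Route

Step 1
Reactants: 1 Meldrum's acid
Product: 2 phenyliodonium ylide of Meldrum's acid
Conditions: PhI(OAc)2, KOH, MeOH, 0 °C
Reagents that add atoms: (diacetoxyiodo)benzene, CC(=O)OI(OC(C)=O)c1ccccc1
Why: Ligand exchange at iodine by the carbon acid (pKa about 5) gives the stabilised iodonium ylide; this is the standard preparation of an isolable carbene precursor that avoids a diazo compound.

Step 2
Reactants: 2 phenyliodonium ylide of Meldrum's acid; 3 4-methylpenta-1,3-diene
Product: 4 (1S)-6,6-dimethyl-1-(2-methylprop-1-enyl)-5,7-dioxaspiro[2.5]octane-4,8-dione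
Conditions: Rh2(PTTL)4 (dirhodium tetrakis[N-phthaloyl-tert-leucinate], 1 mol %, enantiomer giving the (1S)-cyclopropane), 3 (5 equiv), CH2Cl2, 0 °C → rt; recrystallisation
Reagents that add atoms: none
Why: Cyclopropanation by a divalent-rhodium carbenoid generated from the iodonium ylide. The bulky, electrophilic acceptor/acceptor carbenoid should add to the unhindered terminal alkene of 3, where the developing positive charge is allylic; the chiral carboxylate ligands select the alkene face and so set C1 of 4 (the later C2′). Crystallisation of the solid acylal should raise the enantiomeric purity.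

Step 3
Reactants: 5 4-bromo-2-methylbut-1-ene
Product: 6 (3-methylbut-3-enyl)magnesium bromide
Conditions: Mg turnings, I2 (cat.), THF, rt → 40 °C
Reagents that add atoms: magnesium, [Mg]
Why: Grignard formation from a primary homoallylic bromide; the homoallyl/cyclopropylmethyl rearrangement of this reagent is degenerate and leaves its constitution unchanged.

Step 4
Reactants: 4 (1S)-spirocyclopropane; 6 (3-methylbut-3-enyl)magnesium bromide; 7 prenyl bromide (1-bromo-3-methylbut-2-ene)
Product: 10 2,2-dimethyl-5-[(2R)-5-methyl-2-(2-methylprop-1-enyl)hex-5-enyl]-5-(3-methylbut-2-enyl)-1,3-dioxane-4,6-dione, via magnesium cuprate 8 (not isolated), via magnesium enolate 9 (not isolated)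
Conditions: CuBr·SMe2 (1 equiv), 6 (2 equiv), THF, −40 °C; 4, −78 → −30 °C; then 7 (3 equiv), DMPU, −30 °C → rt
Reagents that add atoms: none
Why: The six-membered acylal locks both carbonyl π systems in the alignment in which they accept electron density from the C6–C2′ bond most effectively, which makes 4 an electrophile at C2′ in the manner of a homologous Michael acceptor. Cuprate 8 (monovalent copper) adds oxidatively at C2′ on the face opposite to the departing C6, and reductive elimination from the trivalent-copper intermediate forms the C2′–C3′ bond and leaves enolate 9. The closest known reaction type is the 1,5-addition of organocuprates to cyclopropanes spiro-fused to Meldrum's acid, which runs with inversion at the substituted carbon, combined with C-alkylation of the enolate so formed. No ring is closed. The one new stereocentre, C2′, is controlled by the substrate alone: the (1S) centre of 4 is carried over with inversion and becomes (2R) in 10. The step needs attack at C2′ and not at C1′, at the distal alkene carbon or at a carbonyl group; the allylic character of C2′ directs the soft cuprate there, the two methyl groups on the alkene terminus hinder the 1,7-pathway, and the low basicity of the cuprate spares the acylal. Enolate 9 is then alkylated on carbon by the primary allylic bromide 7, and since C6 still carries two equivalent acyl arms the new quaternary centre is not stereogenic at this stage.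

Step 5
Reactants: 10 dialkylated Meldrum's acid
Product: 11 2-[(2R)-5-methyl-2-(2-methylprop-1-enyl)hex-5-enyl]-2-(3-methylbut-2-enyl)propanedioic acid
Conditions: LiOH, THF/H2O, 40 °C; then HCl (1 M) to pH 2, 0 °C
Reagents that add atoms: water, O
Why: Saponification of an acylal that has no α-hydrogen, so no enolate shields it from hydroxide; acetone is released and the dialkylmalonic acid should not decarboxylate at this temperature, while the brief cold acidification leaves the alkenes alone.

Step 6
Reactants: 11 dialkylmalonic acid
Product: 12 2-[(2R)-5-methyl-2-(2-methylprop-1-enyl)hex-5-enyl]-2-(3-methylbut-2-enyl)propanedioyl dichloride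
Conditions: 1-chloro-N,N,2-trimethylprop-1-en-1-amine (2.4 equiv), CH2Cl2, 0 °C → rt; used crude
Reagents that add atoms: 1-chloro-N,N,2-trimethylprop-1-en-1-amine, CC(C)=C(Cl)N(C)C
Why: Acid chloride formation with an α-chloroenamine under neutral conditions, so that no HCl is released onto the alkenes; without α-hydrogen the dichloride cannot form a ketene.

Step 7
Reactants: 12 dialkylmalonyl dichloride; 13 dimethyl 3-oxopentanedioate
Product: 14 dimethyl 4,6-dihydroxy-5-[(2R)-5-methyl-2-(2-methylprop-1-enyl)hex-5-enyl]-5-(3-methylbut-2-enyl)-2-oxocyclohexa-1(6),3-diene-1,3-dicarboxylate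
Conditions: MgCl2, pyridine, MeCN, 0 °C; slow addition of 12 in CH2Cl2, 0 °C → rt
Reagents that add atoms: none
Why: Two Claisen-type C-acylations of the magnesium-chelated β-keto ester enolates of 13, the second intramolecular and six-membered; chelation favours attack through carbon over oxygen and slow addition favours ring closure over oligomerisation. This assembles C5, C4a, C8a, C8 and C7 of ring A around C6.

Step 8
Reactants: 14 ring A diester
Product: 16 2-[(2R)-5-methyl-2-(2-methylprop-1-enyl)hex-5-enyl]-2-(3-methylbut-2-enyl)cyclohexane-1,3,5-trione, via dicarboxylic acid 15 (not isolated)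
Conditions: NaOH (2 M, aq), dioxane, 90 °C; then HCl to pH 3, 0 → 40 °C
Reagents that add atoms: none
Why: Saponification followed by decarboxylation of the vinylogous β-keto acids, as for phloroglucinol carboxylic acids; in base the ring is a delocalised enolate and so should resist retro-Claisen cleavage, and the mild acidification spares the prenyl groups.

Step 9
Reactants: 16 symmetric trione; 17 (E)-cinnamaldehyde
Product: 18 (4R,8S)-2-hydroxy-8-[(2R)-5-methyl-2-(2-methylprop-1-enyl)hex-5-enyl]-8-(3-methylbut-2-enyl)-4-phenyl-3,4-dihydro-2H-chromene-5,7(6H,8H)-dione (both anomers; ring–chain tautomers)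
Conditions: (R)-2-[diphenyl(trimethylsilyloxy)methyl]pyrrolidine (15 mol %), 17 as limiting reagent, CH2Cl2, −10 °C → rt
Reagents that add atoms: none
Why: Iminium-catalysed Michael addition of a cyclic 1,3-dicarbonyl compound to an enal, followed by lactol closure. The (R)-catalyst shields the Si face of the iminium β-carbon, so the ring carbon adds to the Re face and gives the (R)-benzylic centre. The choice between the two diastereotopic ring CH2 positions, which fixes C6, rests only on the catalyst pocket and the size difference of the two C6 substituents; the C6 epimer is carried along and removed at step 11.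

Step 10
Reactants: 18 lactol
Product: 19 (4R,8S)-8-[(2R)-5-methyl-2-(2-methylprop-1-enyl)hex-5-enyl]-8-(3-methylbut-2-enyl)-4-phenyl-3,4-dihydro-2H-chromene-2,5,7(6H,8H)-trione
Conditions: pyridinium chlorochromate [C5H5NH][CrO3Cl], 4 Å molecular sieves, CH2Cl2, 0 °C → rt
Reagents that add atoms: none
Why: Oxidation of a lactol to the lactone by hexavalent chromium, the usual follow-up for adducts of this aminocatalytic reaction; the isolated alkenes are inert under these conditions, and a lactol closed on the other enol oxygen would converge on the same ester in step 11.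

Step 11
Reactants: 19 enol lactone
Product: 20 prop-2-enyl (3R)-3-[(3S)-2-hydroxy-3-[(2R)-5-methyl-2-(2-methylprop-1-enyl)hex-5-enyl]-3-(3-methylbut-2-enyl)-4,6-dioxocyclohex-1-en-1-yl]-3-phenylpropanoate
Conditions: K2CO3 (1.5 equiv), prop-2-en-1-ol, THF, 0 °C → rt; HCl (0.5 M) to pH 4, 0 °C; chromatographic removal of the C6 epimer
Reagents that add atoms: prop-2-en-1-ol, C=CCO
Why: Alcoholysis of an enol lactone, which is a vinylogous anhydride and acylates the alkoxide readily; this frees the enol oxygen and masks the acid as an ester that can later be removed without acid or hydroxide.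

Step 12
Reactants: 21 methyl (R)-3-hydroxybutanoate
Product: 23 methyl (2R,3R)-3-hydroxy-2-methylbutanoate, via dilithium dianion 22 (not isolated)
Conditions: LiN(iPr)2 (2.2 equiv), THF, −78 → −20 °C; MeI, DMPU, −78 → −10 °C
Reagents that add atoms: iodomethane, CI
Why: Fráter–Seebach alkylation; the chelated alkoxide enolate is methylated on the face anti to the C3 methyl group, which sets the new centre (later C3 of ring B) anti to the carbinol (later C2).

Step 13
Reactants: 23 anti hydroxy ester
Product: 24 methyl (2R,3R)-3-[tert-butyl(dimethyl)silyl]oxy-2-methylbutanoate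
Conditions: TBSCl, imidazole, DMF, rt
Reagents that add atoms: tert-butyl(chloro)dimethylsilane, CC(C)(C)[Si](C)(C)Cl
Why: Silylation of a secondary alcohol, so that the acid can be activated in step 15 without self-acylation.

Step 14
Reactants: 24 silyl ether ester
Product: 25 (2R,3R)-3-[tert-butyl(dimethyl)silyl]oxy-2-methylbutanoic acid
Conditions: LiOH, THF/MeOH/H2O, 0 °C → rt; then HCl (1 M) to pH 3, 0 °C
Reagents that add atoms: water, O
Why: Saponification; at low temperature a β-silyloxy ester should be hydrolysed faster than it epimerises or eliminates.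

Step 15
Reactants: 20 ring A allyl ester; 25 silyloxy acid
Product: 27 prop-2-enyl (3R)-3-[(3S)-5-{(2R,3R)-3-[tert-butyl(dimethyl)silyl]oxy-2-methylbutanoyl}-2,6-dihydroxy-3-[(2R)-5-methyl-2-(2-methylprop-1-enyl)hex-5-enyl]-3-(3-methylbut-2-enyl)-4-oxocyclohexa-1,5-dien-1-yl]-3-phenylpropanoate, via enol ester 26 (not isolated)
Conditions: DCC, DMAP, CH2Cl2, 0 °C → rt
Reagents that add atoms: none
Why: Carbodiimide O-acylation of the vinylogous acid followed by DMAP-mediated O→C acyl shift, the standard route to 2-acyl-1,3-diones. C4a is the only ring carbon that can give an enolisable triketone, and the triketone is deprotonated as it forms, which protects the α-stereocentre of the acyl group.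

Step 16
Reactants: 27 silyloxy triketone
Product: 29 prop-2-enyl (3R)-3-[(2R,3R,6S)-4-hydroxy-2,3-dimethyl-6-[(2R)-5-methyl-2-(2-methylprop-1-enyl)hex-5-enyl]-6-(3-methylbut-2-enyl)-5,7-dioxo-2,3,6,7-tetrahydro-5H-chromen-8-yl]-3-phenylpropanoate, via hydroxy triketone 28 (not isolated)
Conditions: HF·pyridine, pyridine, THF, 0 °C → rt; then pyridinium p-toluenesulfonate, 4 Å molecular sieves, CH2Cl2, rt → 35 °C
Reagents that add atoms: none
Why: Desilylation followed by cyclodehydration of the hydroxy triketone to the dihydropyranone. The hydroxyl should add to the C8a carbonyl, whose ring neighbours are both trigonal, in preference to C5, which is shielded by the quaternary C6. The C2–O bond is not broken, so C2 is retained and the anti acid gives the trans-2,3-dimethyl ring with the chelated C4 enol/C5 carbonyl pair intact.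

Step 17
Reactants: 29 allyl ester of the target
Product: 30 (3R)-3-[(2R,3R,6S)-4-hydroxy-2,3-dimethyl-6-[(2R)-5-methyl-2-(2-methylprop-1-enyl)hex-5-enyl]-6-(3-methylbut-2-enyl)-5,7-dioxo-2,3,6,7-tetrahydro-5H-chromen-8-yl]-3-phenylpropanoic acid
Conditions: Pd(PPh3)4 (5 mol %), morpholine, THF, rt; NaH2PO4 (aq)
Reagents that add atoms: none
Why: Allyl transfer of the Tsuji–Trost type; zerovalent palladium ionises the allyl ester and morpholine captures the allyl group, under neutral conditions that touch neither the unactivated alkenes nor C3 nor ring B.

## Compound list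

1 | Meldrum's acid (2,2-dimethyl-1,3-dioxane-4,6-dione) | CC1(C)OC(=O)CC(=O)O1 | starting material
2 | 2,2-dimethyl-5-(phenyliodonio)-1,3-dioxane-4,6-dion-5-ide (phenyliodonium ylide) | CC1(C)OC(=O)[C-]([I+]c2ccccc2)C(=O)O1 | intermediate
3 | 4-methylpenta-1,3-diene | C=CC=C(C)C | starting material
4 | (1S)-6,6-dimethyl-1-(2-methylprop-1-enyl)-5,7-dioxaspiro[2.5]octane-4,8-dione | CC1(C)OC(=O)C2(C[C@H]2C=C(C)C)C(=O)O1 | intermediate
5 | 4-bromo-2-methylbut-1-ene | C=C(C)CCBr | starting material
6 | (3-methylbut-3-enyl)magnesium bromide | C=C(C)CC[Mg]Br | intermediate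
7 | prenyl bromide (1-bromo-3-methylbut-2-ene) | CC(C)=CCBr | starting material
8 | bromomagnesium bis(3-methylbut-3-enyl)cuprate | C=C(C)CC[Cu-]CCC(C)=C.[Mg+]Br | intermediate
9 | bromomagnesium enolate of 2,2-dimethyl-5-[(2R)-5-methyl-2-(2-methylprop-1-enyl)hex-5-enyl]-1,3-dioxane-4,6-dione | C=C(C)CC[C@@H](C=C(C)C)CC1=C([O-])OC(C)(C)OC1=O.[Mg+]Br | intermediate
10 | 2,2-dimethyl-5-[(2R)-5-methyl-2-(2-methylprop-1-enyl)hex-5-enyl]-5-(3-methylbut-2-enyl)-1,3-dioxane-4,6-dione | C=C(C)CC[C@@H](C=C(C)C)CC1(CC=C(C)C)C(=O)OC(C)(C)OC1=O | intermediate
11 | 2-[(2R)-5-methyl-2-(2-methylprop-1-enyl)hex-5-enyl]-2-(3-methylbut-2-enyl)propanedioic acid | C=C(C)CC[C@@H](C=C(C)C)CC(CC=C(C)C)(C(=O)O)C(=O)O | intermediate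
12 | 2-[(2R)-5-methyl-2-(2-methylprop-1-enyl)hex-5-enyl]-2-(3-methylbut-2-enyl)propanedioyl dichloride | C=C(C)CC[C@@H](C=C(C)C)CC(CC=C(C)C)(C(=O)Cl)C(=O)Cl | intermediate
13 | dimethyl 3-oxopentanedioate | COC(=O)CC(=O)CC(=O)OC | starting material
14 | dimethyl 4,6-dihydroxy-5-[(2R)-5-methyl-2-(2-methylprop-1-enyl)hex-5-enyl]-5-(3-methylbut-2-enyl)-2-oxocyclohexa-1(6),3-diene-1,3-dicarboxylate | C=C(C)CC[C@@H](C=C(C)C)CC1(CC=C(C)C)C(O)=C(C(=O)OC)C(=O)C(C(=O)OC)=C1O | intermediate
15 | 4,6-dihydroxy-5-[(2R)-5-methyl-2-(2-methylprop-1-enyl)hex-5-enyl]-5-(3-methylbut-2-enyl)-2-oxocyclohexa-1(6),3-diene-1,3-dicarboxylic acid | C=C(C)CC[C@@H](C=C(C)C)CC1(CC=C(C)C)C(O)=C(C(=O)O)C(=O)C(C(=O)O)=C1O | intermediate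
16 | 2-[(2R)-5-methyl-2-(2-methylprop-1-enyl)hex-5-enyl]-2-(3-methylbut-2-enyl)cyclohexane-1,3,5-trione | C=C(C)CC[C@@H](C=C(C)C)CC1(CC=C(C)C)C(=O)CC(=O)CC1=O | intermediate
17 | (E)-cinnamaldehyde | O=C/C=C/c1ccccc1 | starting material
18 | (4R,8S)-2-hydroxy-8-[(2R)-5-methyl-2-(2-methylprop-1-enyl)hex-5-enyl]-8-(3-methylbut-2-enyl)-4-phenyl-3,4-dihydro-2H-chromene-5,7(6H,8H)-dione | C=C(C)CC[C@@H](C=C(C)C)C[C@@]1(CC=C(C)C)C(=O)CC(=O)C2=C1OC(O)C[C@@H]2c1ccccc1 | intermediate
19 | (4R,8S)-8-[(2R)-5-methyl-2-(2-methylprop-1-enyl)hex-5-enyl]-8-(3-methylbut-2-enyl)-4-phenyl-3,4-dihydro-2H-chromene-2,5,7(6H,8H)-trione | C=C(C)CC[C@@H](C=C(C)C)C[C@@]1(CC=C(C)C)C(=O)CC(=O)C2=C1OC(=O)C[C@@H]2c1ccccc1 | intermediate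
20 | prop-2-enyl (3R)-3-[(3S)-2-hydroxy-3-[(2R)-5-methyl-2-(2-methylprop-1-enyl)hex-5-enyl]-3-(3-methylbut-2-enyl)-4,6-dioxocyclohex-1-en-1-yl]-3-phenylpropanoate | C=C(C)CC[C@@H](C=C(C)C)C[C@@]1(CC=C(C)C)C(=O)CC(=O)C([C@H](CC(=O)OCC=C)c2ccccc2)=C1O | intermediate
21 | methyl (R)-3-hydroxybutanoate | COC(=O)C[C@@H](C)O | starting material
22 | dilithium dianion of methyl (R)-3-hydroxybutanoate | COC([O-])=C[C@@H](C)[O-].[Li+].[Li+] | intermediate
23 | methyl (2R,3R)-3-hydroxy-2-methylbutanoate | COC(=O)[C@H](C)[C@@H](C)O | intermediate
24 | methyl (2R,3R)-3-[tert-butyl(dimethyl)silyl]oxy-2-methylbutanoate | COC(=O)[C@H](C)[C@@H](C)O[Si](C)(C)C(C)(C)C | intermediate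
25 | (2R,3R)-3-[tert-butyl(dimethyl)silyl]oxy-2-methylbutanoic acid | OC(=O)[C@H](C)[C@@H](C)O[Si](C)(C)C(C)(C)C | intermediate
26 | enol ester of 20 with 25 (drawn acylated on the C8a oxygen; one of the interconverting enol esters) | C=C(C)CC[C@@H](C=C(C)C)C[C@@]1(CC=C(C)C)C(=O)CC(OC(=O)[C@H](C)[C@@H](C)O[Si](C)(C)C(C)(C)C)=C([C@H](CC(=O)OCC=C)c2ccccc2)C1=O | intermediate
27 | prop-2-enyl (3R)-3-[(3S)-5-{(2R,3R)-3-[tert-butyl(dimethyl)silyl]oxy-2-methylbutanoyl}-2,6-dihydroxy-3-[(2R)-5-methyl-2-(2-methylprop-1-enyl)hex-5-enyl]-3-(3-methylbut-2-enyl)-4-oxocyclohexa-1,5-dien-1-yl]-3-phenylpropanoate | C=C(C)CC[C@@H](C=C(C)C)C[C@@]1(CC=C(C)C)C(=O)C(C(=O)[C@H](C)[C@@H](C)O[Si](C)(C)C(C)(C)C)=C(O)C([C@H](CC(=O)OCC=C)c2ccccc2)=C1O | intermediate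
28 | prop-2-enyl (3R)-3-[(3S)-2,6-dihydroxy-5-[(2R,3R)-3-hydroxy-2-methylbutanoyl]-3-[(2R)-5-methyl-2-(2-methylprop-1-enyl)hex-5-enyl]-3-(3-methylbut-2-enyl)-4-oxocyclohexa-1,5-dien-1-yl]-3-phenylpropanoate | C=C(C)CC[C@@H](C=C(C)C)C[C@@]1(CC=C(C)C)C(=O)C(C(=O)[C@H](C)[C@@H](C)O)=C(O)C([C@H](CC(=O)OCC=C)c2ccccc2)=C1O | intermediate
29 | prop-2-enyl (3R)-3-[(2R,3R,6S)-4-hydroxy-2,3-dimethyl-6-[(2R)-5-methyl-2-(2-methylprop-1-enyl)hex-5-enyl]-6-(3-methylbut-2-enyl)-5,7-dioxo-2,3,6,7-tetrahydro-5H-chromen-8-yl]-3-phenylpropanoate | C=C(C)CC[C@@H](C=C(C)C)C[C@@]1(CC=C(C)C)C(=O)C2=C(O)[C@H](C)[C@@H](C)OC2=C([C@H](CC(=O)OCC=C)c2ccccc2)C1=O | intermediate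
30 | (3R)-3-[(2R,3R,6S)-4-hydroxy-2,3-dimethyl-6-[(2R)-5-methyl-2-(2-methylprop-1-enyl)hex-5-enyl]-6-(3-methylbut-2-enyl)-5,7-dioxo-2,3,6,7-tetrahydro-5H-chromen-8-yl]-3-phenylpropanoic acid | C=C(C)CC[C@@H](C=C(C)C)C[C@@]1(CC=C(C)C)C(=O)C2=C(O)[C@H](C)[C@@H](C)OC2=C([C@H](CC(=O)O)c2ccccc2)C1=O | target

## Step count and least certain steps

Total: 17 steps. Longest linear sequence: 13 steps (steps 1, 2, 4 to 11 and 15 to 17, from 1 to 30).

Step 4 (key step). The most likely failure is loss of stereochemical fidelity. The strongly donor-substituted cyclopropane can ionise, helped by magnesium halide, to an allyl cation/enolate ion pair before the cuprate arrives, which would erode the transfer of configuration to C2′. Attack on an acylal carbonyl is the second risk.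
Fallback, setting out from 3 and returning at 11. It uses a less activated diester, which should not ionise and has less electrophilic carbonyl groups, and it separates ring opening from alkylation. Dimethyl malonate is converted with PhI(OAc)2 and KOH into dimethyl 2-(phenyliodonio)propanedioate ylide F1. The same dirhodium-catalysed carbene transfer to 3, with the enantiomer of the catalyst that sets the (2S) centre, gives dimethyl (2S)-2-(2-methylprop-1-enyl)cyclopropane-1,1-dicarboxylate F2. The cuprate made from 6 and CuBr·SMe2 opens the cyclopropane with inversion to dimethyl 2-[(2R)-5-methyl-2-(2-methylprop-1-enyl)hex-5-enyl]propanedioate F3, which is isolated. NaH and 7 in THF then give dimethyl 2-[(2R)-5-methyl-2-(2-methylprop-1-enyl)hex-5-enyl]-2-(3-methylbut-2-enyl)propanedioate F4, and KOH in aqueous ethanol at reflux leads back to 11.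

Step 9. The likely failure is poor discrimination between the two diastereotopic ring CH2 positions, which would give the C6 epimer alongside 18. The catalyst should control the benzylic centre reliably, but C6 depends on the modest size difference between a prenyl group and a β-branched CH2R group. A second addition of 17 to the remaining ring CH2 group is also possible.
Fallback, setting out from 16 and 17 and returning at 19: an oxidative carbene-catalysed annulation. It uses (5aS,10bR)-2-mesityl-5a,10b-dihydro-4H,6H-indeno[2,1-b][1,2,4]triazolo[4,3-d][1,4]oxazin-2-ium chloride, or its enantiomer, whichever gives the (R)-benzylic centre, with K2CO3 and 3,3′,5,5′-tetra-tert-butyl-4,4′-diphenoquinone as oxidant. The unsaturated acyl azolium binds the enol oxygen next to C6 before the C–C bond forms, so the C6 substituents sit at the reacting site in a closed transition state. The lactone forms at once, which also removes the free aldehyde that allows a second addition.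

Step 16. The likely failures are closure of ring B on the C5 carbonyl instead of C8a, dehydration of the β-hydroxy ketone to the enone followed by non-stereospecific re-closure, and acid-promoted cyclisation of a prenyl group onto an enol oxygen.
Fallback, setting out from 20 and returning at 29. The polarity of the closure is reversed, so that an enol oxygen displaces an activated C2 hydroxyl with inversion under neutral Mitsunobu conditions; this calls for the syn acid. (4R)-4-Benzyl-3-propanoyl-1,3-oxazolidin-2-one undergoes an Evans syn aldol reaction with acetaldehyde (Bu2BOTf, iPr2NEt) to give (4R)-4-benzyl-3-[(2R,3S)-3-hydroxy-2-methylbutanoyl]-1,3-oxazolidin-2-one F5. TBSOTf and 2,6-lutidine give (4R)-4-benzyl-3-[(2R,3S)-3-[tert-butyl(dimethyl)silyl]oxy-2-methylbutanoyl]-1,3-oxazolidin-2-one F6, and LiOH/H2O2 releases (2R,3S)-3-[tert-butyl(dimethyl)silyl]oxy-2-methylbutanoic acid F7. DCC/DMAP acylation of 20 with this acid gives the (2R,3S)-silyloxy triketone F8, and buffered HF·pyridine gives the (2R,3S)-hydroxy triketone F9. PPh3 and diisopropyl azodicarboxylate then close ring B with inversion at C2 to 29.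

Step 7. The likely failure is closure of the second acylation on the enol oxygen, which would give a pyrandione, or intermolecular acylation to oligomers.
Fallback, setting out from 10 and returning at 14, with the ring closed by an ester condensation under alkoxide equilibration, where the trione enolate is the thermodynamic sink. NaOMe in MeOH opens 10 to the malonic half ester (4R)-2-methoxycarbonyl-7-methyl-2-(3-methylbut-2-enyl)-4-(2-methylprop-1-enyl)oct-7-enoic acid F10. The chloroenamine of step 6 converts it into methyl (4R)-2-carbonochloridoyl-7-methyl-2-(3-methylbut-2-enyl)-4-(2-methylprop-1-enyl)oct-7-enoate F11. This acid chloride C-acylates the magnesium enolate of 13 once (MgCl2, pyridine) to give dimethyl 2-[(4R)-2-methoxycarbonyl-7-methyl-2-(3-methylbut-2-enyl)-4-(2-methylprop-1-enyl)oct-7-enoyl]-3-oxopentanedioate F12, and NaOMe in MeOH closes it by Dieckmann condensation to 14.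

Step 2. The likely failures are insufficient enantioselectivity or site selectivity on this diene, or ring opening of the sensitive cyclopropane on the Lewis-acidic catalyst.
Fallback, setting out from 2 and 3 and returning at 4: cyclopropanation with the achiral catalyst Rh2(OAc)4 gives racemic 6,6-dimethyl-1-(2-methylprop-1-enyl)-5,7-dioxaspiro[2.5]octane-4,8-dione F13, and the (1S)-enantiomer 4 is separated from it by preparative chromatography on a chiral stationary phase.

## Further compounds

F1 | step 4 | dimethyl 2-(phenyliodonio)propanedioate ylide | COC(=O)[C-]([I+]c1ccccc1)C(=O)OC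
F2 | step 4 | dimethyl (2S)-2-(2-methylprop-1-enyl)cyclopropane-1,1-dicarboxylate | COC(=O)C1(C[C@H]1C=C(C)C)C(=O)OC
F3 | step 4 | dimethyl 2-[(2R)-5-methyl-2-(2-methylprop-1-enyl)hex-5-enyl]propanedioate | C=C(C)CC[C@@H](C=C(C)C)CC(C(=O)OC)C(=O)OC
F4 | step 4 | dimethyl 2-[(2R)-5-methyl-2-(2-methylprop-1-enyl)hex-5-enyl]-2-(3-methylbut-2-enyl)propanedioate | C=C(C)CC[C@@H](C=C(C)C)CC(CC=C(C)C)(C(=O)OC)C(=O)OC
F0 | step 9 | none | none
F5 | step 16 | (4R)-4-benzyl-3-[(2R,3S)-3-hydroxy-2-methylbutanoyl]-1,3-oxazolidin-2-one | O=C1OC[C@@H](Cc2ccccc2)N1C(=O)[C@H](C)[C@H](C)O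
F6 | step 16 | (4R)-4-benzyl-3-[(2R,3S)-3-[tert-butyl(dimethyl)silyl]oxy-2-methylbutanoyl]-1,3-oxazolidin-2-one | O=C1OC[C@@H](Cc2ccccc2)N1C(=O)[C@H](C)[C@H](C)O[Si](C)(C)C(C)(C)C
F7 | step 16 | (2R,3S)-3-[tert-butyl(dimethyl)silyl]oxy-2-methylbutanoic acid | OC(=O)[C@H](C)[C@H](C)O[Si](C)(C)C(C)(C)C
F8 | step 16 | prop-2-enyl (3R)-3-[(3S)-5-{(2R,3S)-3-[tert-butyl(dimethyl)silyl]oxy-2-methylbutanoyl}-2,6-dihydroxy-3-[(2R)-5-methyl-2-(2-methylprop-1-enyl)hex-5-enyl]-3-(3-methylbut-2-enyl)-4-oxocyclohexa-1,5-dien-1-yl]-3-phenylpropanoate | C=C(C)CC[C@@H](C=C(C)C)C[C@@]1(CC=C(C)C)C(=O)C(C(=O)[C@H](C)[C@H](C)O[Si](C)(C)C(C)(C)C)=C(O)C([C@H](CC(=O)OCC=C)c2ccccc2)=C1O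
F9 | step 16 | prop-2-enyl (3R)-3-[(3S)-2,6-dihydroxy-5-[(2R,3S)-3-hydroxy-2-methylbutanoyl]-3-[(2R)-5-methyl-2-(2-methylprop-1-enyl)hex-5-enyl]-3-(3-methylbut-2-enyl)-4-oxocyclohexa-1,5-dien-1-yl]-3-phenylpropanoate | C=C(C)CC[C@@H](C=C(C)C)C[C@@]1(CC=C(C)C)C(=O)C(C(=O)[C@H](C)[C@H](C)O)=C(O)C([C@H](CC(=O)OCC=C)c2ccccc2)=C1O
F10 | step 7 | (4R)-2-methoxycarbonyl-7-methyl-2-(3-methylbut-2-enyl)-4-(2-methylprop-1-enyl)oct-7-enoic acid (malonic half ester; both epimers at C2) | C=C(C)CC[C@@H](C=C(C)C)CC(CC=C(C)C)(C(=O)O)C(=O)OC
F11 | step 7 | methyl (4R)-2-carbonochloridoyl-7-methyl-2-(3-methylbut-2-enyl)-4-(2-methylprop-1-enyl)oct-7-enoate (both epimers at C2) | C=C(C)CC[C@@H](C=C(C)C)CC(CC=C(C)C)(C(=O)Cl)C(=O)OC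
F12 | step 7 | dimethyl 2-[(4R)-2-methoxycarbonyl-7-methyl-2-(3-methylbut-2-enyl)-4-(2-methylprop-1-enyl)oct-7-enoyl]-3-oxopentanedioate | C=C(C)CC[C@@H](C=C(C)C)CC(CC=C(C)C)(C(=O)OC)C(=O)C(C(=O)OC)C(=O)CC(=O)OC
F13 | step 2 | racemic 6,6-dimethyl-1-(2-methylprop-1-enyl)-5,7-dioxaspiro[2.5]octane-4,8-dione | CC1(C)OC(=O)C2(CC2C=C(C)C)C(=O)O1
A1 | alternative 1 | 3-(3-methylbut-3-enyl)-4a-(3-methylbut-2-enyl)-2,3,4,4a-tetrahydrochromene-5,7(6H)-dione closed through O5, with the 3- and 4a-substituents trans | C=C(C)CC[C@@H]2C[C@@]1(CC=C(C)C)C(OC2)=CC(=O)CC1=O
A2 | alternative 2 | lactol from closure of the C2′ aldehyde on O5 of the aromatic chromanone core (methyl ester, triisopropylsilyl ether; lactol carbon as a mixture) | C=C(C)CC[C@@H](C(O)O1)Cc2c1c3C(=O)[C@H](C)[C@@H](C)Oc3c([C@H](CC(=O)OC)c3ccccc3)c2O[Si](C(C)C)(C(C)C)C(C)C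
A3 | alternative 3 | tert-butyl ester of the target | C=C(C)CC[C@@H](C=C(C)C)C[C@@]1(CC=C(C)C)C(=O)C2=C(O)[C@H](C)[C@@H](C)OC2=C([C@H](CC(=O)OC(C)(C)C)c2ccccc2)C1=O
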